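Assumption 1: CIP analysis of the given SMILES (enol tautomer as drawn, priorities syncarpyl C > aryl C > i-Pr > H) gives R at both methine carbons, so the target is the chiral (R,R) isomer and not the meso form.
Assumption 2: the sense of induction in step 2 has to be confirmed experimentally. (R)-ligand → (4R,10R) is assumed, and the (S)-ligand is equally available if the sense is reversed.

## Retrosynthetic overview
1. The usual acylphloroglucinol + isobutylidene-syncarpic acid Michael union is avoided, and syncarpic acid is never used. Both syncarpic rings are built last on a chiral bis-lactone.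
2. Target = acylated bis-dihydrocoumarin 6 + 2 × tetramethylcyclobutane-1,3-dione 9 (an exact atom sum). The lactone enolate opens the strained dione, then a lactone-to-carbocycle Claisen closes each trione ring and frees the phenol.
3. The hexanoyl group goes onto the only free arene CH by Friedel–Crafts acylation. It is masked as a silyl enol ether so that no Baker–Venkataraman acyl transfer can occur.
4. Both stereocentres are set in one operation by a double Cu–H asymmetric conjugate reduction of a flat bis(4-isopropylcoumarin).
5. Ring order: arene (purchased) → two pyranones (double Pechmann) → two cyclohexanetriones, with both pyranones consumed.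

## Route

**Step 1**
Reactants: 1 phloroglucinol; 2 ethyl 4-methyl-3-oxopentanoate (2.3 equiv)
Product: 3, 5-hydroxy-4,10-diisopropyl-2H,8H-pyrano[2,3-f]chromene-2,8-dione (angular "head-to-tail" bis-coumarin with one free OH at C5 and one free CH at C6)
Conditions: CF3SO3H (neat), 0 → 60 °C; ice quench; recrystallise
Reagents that add atoms: ethyl 4-methyl-3-oxopentanoate, CCOC(=O)CC(=O)C(C)C
Why: This is a double Pechmann condensation in which the second annulation goes through the 7-OH/C8 site of the first-formed 5,7-dihydroxy-4-isopropylcoumarin because the 5-OH is shielded by the peri isopropyl group, and any regioisomeric bis-lactone would converge on the same target because all lactone C–O bonds are cleaved later.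

**Step 2**
Reactants: 3
Product: 4, (4R,10R)-5-hydroxy-4,10-diisopropyl-3,4,9,10-tetrahydro-2H,8H-pyrano[2,3-f]chromene-2,8-dione
Conditions: CuCl/NaOt-Bu (5 mol %), (R)-DTBM-SEGPHOS (5.5 mol %), HBpin (4 equiv), toluene–THF, rt; aq NH4Cl; chromatography or recrystallisation
Reagents that add atoms: none (HBpin supplies H only; the phenol is borylated transiently)
Why: In this Cu–H-catalysed asymmetric 1,4-reduction of 4-substituted coumarins, ligated CuH delivers hydride to C4 and C10 of the planar, face-exposed lactones under catalyst control (both R), the boron enolates prevent over-reduction, and the minor R,S/S,R products (which would lead to meso material) are separable diastereomers, so the ee of 4 is amplified (Horeau effect).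

**Step 3**
Reactants: 4; 5 hexanoyl chloride
Product: 6, (4R,10R)-6-hexanoyl-5-hydroxy-4,10-diisopropyl-3,4,9,10-tetrahydro-2H,8H-pyrano[2,3-f]chromene-2,8-dione
Conditions: 5 (1.5 equiv), AlCl3 (4 equiv), ClCH2CH2Cl–PhNO2, 0 → 50 °C; cold aq HCl
Reagents that add atoms: hexanoyl chloride, CCCCCC(=O)Cl
Why: Friedel–Crafts acylation (or O-acylation followed by Fries rearrangement) can only occur at C6, the single free position ortho to the OH, while lactone Fries or indanone pathways are blocked by full substitution and the stereocentres cannot ionise because the cation would be an unstabilised secondary cation β to a carbonyl.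

**Step 4**
Reactants: 6; 7 TBSOTf
Product: 8, (4R,10R)-5-(TBSO)-6-[(Z)-1-(TBSO)hex-1-en-1-yl]-4,10-diisopropyl-3,4,9,10-tetrahydro-2H,8H-pyrano[2,3-f]chromene-2,8-dione (the E/Z ratio is inconsequential)
Conditions: TBSOTf (3 equiv), Et3N (5 equiv), CH2Cl2, 0 °C → rt; NaHCO3 work-up
Reagents that add atoms: tert-butyldimethylsilyl triflate, CC(C)(C)[Si](C)(C)OS(=O)(=O)C(F)(F)F
Why: Soft enolisation and silylation (no free enolate is formed) masks the acidic OH and the enolisable ketone, so that in steps 5–6 no hexanoyl enolate can add to 9 or undergo Baker–Venkataraman transfer onto the adjacent O7 lactone.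

**Step 5**
Reactants: 8; 9 2,2,4,4-tetramethylcyclobutane-1,3-dione (3 equiv)
Product: 10, the 3,9-bis(2,2,4-trimethyl-3-oxopentanoyl) derivative of 8. C4 and C10 are spatially unchanged but are now labelled 4S,10S because of a CIP priority switch. C3 and C9 are labile (epimers and enols) and are destroyed in step 6.
Conditions: LiHMDS (2.3 equiv), THF, –78 °C; 9, –78 → –20 °C; AcOH quench
Reagents that add atoms: 2,2,4,4-tetramethylcyclobutane-1,3-dione, CC1(C)C(=O)C(C)(C)C1=O
Why: Proposed new method: each lactone enolate adds anti to the pseudo-axial isopropyl group onto the non-enolisable, strained cyclobutanedione C=O, the aldolate fragments irreversibly by strain-releasing retro-Claisen to a tertiary enolate, and that enolate is quenched by proton transfer from the new β-keto-lactone C–H; the closest known reaction type is the ring opening of this dione by alkoxides, amines and organometallics to give 2,2,4-trimethyl-3-oxopentanoyl derivatives.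

**Step 6**
Reactants: 10
Product: 11, myrtucommulone F, (R,R): 2-hexanoylphloroglucinol carrying at C4 and C6 an (R)-CH(i-Pr) group bonded to C2 of enolised 4,4,6,6-tetramethylcyclohexane-1,3,5-trione
Conditions: KH (6 equiv), 18-crown-6 (cat.), THF, 0 → 40 °C; AcOH, –20 °C; then Et3N·3HF, THF, 0 °C → rt
Reagents that add atoms: none
Why: Proposed new method: KH forms in each arm the dianion (β-keto-lactone enolate plus hindered isopropyl-ketone enolate), the aryl β-keto ester either is attacked directly or expels its phenoxide by E1cB to an acylketene, and the tertiary enolate carbon closes the six-membered trione (any O-acylated enol lactone is reopened by the tethered phenoxide), driven by formation of a phenoxide and a pKa ~5 trione enolate whose anionic form cannot leave by retro-Michael, so the β-stereocentres are untouched before fluoride removes both silyl groups; the closest known reaction types are the alkoxide-catalysed conversion of dimethylketene dimer into hexamethylcyclohexane-1,3,5-trione and the phloroglucinol-forming Claisen cyclisation of 3,5-dioxo esters.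

## Compound list
1 | phloroglucinol | Oc1cc(O)cc(O)c1 | starting material
2 | ethyl 4-methyl-3-oxopentanoate | CCOC(=O)CC(=O)C(C)C | starting material
3 | 5-hydroxy-4,10-diisopropyl-2H,8H-pyrano[2,3-f]chromene-2,8-dione | Oc1cc2OC(=O)C=C(C(C)C)c2c2OC(=O)C=C(C(C)C)c12 | intermediate
4 | (4R,10R)-tetrahydro bis-lactone | Oc1cc2OC(=O)C[C@H](C(C)C)c2c2OC(=O)C[C@H](C(C)C)c12 | intermediate
5 | hexanoyl chloride | CCCCCC(=O)Cl | starting material
6 | (4R,10R)-6-hexanoyl bis-lactone | Oc1c(C(=O)CCCCC)c2OC(=O)C[C@H](C(C)C)c2c2OC(=O)C[C@H](C(C)C)c12 | intermediate
7 | TBSOTf | CC(C)(C)[Si](C)(C)OS(=O)(=O)C(F)(F)F | starting material (reagent)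
8 | (4R,10R)-5-OTBS, 6-(Z)-silyl enol ether bis-lactone | CC(C)(C)[Si](C)(C)Oc1c(/C(O[Si](C)(C)C(C)(C)C)=C/CCCC)c2OC(=O)C[C@H](C(C)C)c2c2OC(=O)C[C@H](C(C)C)c12 | intermediate
9 | 2,2,4,4-tetramethylcyclobutane-1,3-dione | CC1(C)C(=O)C(C)(C)C1=O | starting material
10 | (4S,10S)-3,9-bis(2,2,4-trimethyl-3-oxopentanoyl) derivative of 8 (C3/C9 labile, left undefined) | CC(C)(C)[Si](C)(C)Oc1c(/C(O[Si](C)(C)C(C)(C)C)=C/CCCC)c2OC(=O)C(C(=O)C(C)(C)C(=O)C(C)C)[C@H](C(C)C)c2c2OC(=O)C(C(=O)C(C)(C)C(=O)C(C)C)[C@H](C(C)C)c12 | intermediate
11 | myrtucommulone F, (R,R) | CCCCCC(=O)c1c(O)c([C@H](C2=C(O)C(C)(C)C(=O)C(C)(C)C2=O)C(C)C)c(O)c([C@H](C2=C(O)C(C)(C)C(=O)C(C)(C)C2=O)C(C)C)c1O | target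

## Totals
Total steps: 6. Longest linear sequence: 6 (fully linear; every partner is commercial).

## Steps most likely to fail, with fallbacks
1. **Step 5.** A hindered secondary enolate must attack a neopentyl-flanked ketone, and the aryl-lactone enolate can collapse to a ketene on warming.
   - Fallback: form this C–C bond before the stereocentre exists.
   - Open 9 with the small enolate of methyl acetate to give methyl 4,4,6-trimethyl-3,5-dioxoheptanoate.
   - Condense that ester with 2,4-diformyl-6-hexanoylphloroglucinol (Duff diformylation of hexanoylphloroglucinol) by Knoevenagel–lactonisation to a flat bis(3-acylcoumarin).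
   - Mask the ketone as in step 4, then set both stereocentres by Cu/phosphoramidite-catalysed asymmetric conjugate addition of i-Pr2Zn at C4. This gives a step-10-type intermediate (possibly a lactone regioisomer, which converges on the same target).
2. **Step 6.** The lactone carbonyl is deactivated by enolate conjugation, O-acylation may compete with C-acylation, and the reacting species is a tetra-anion.
   - Fallback: reverse the polarity of the ring closure.
   - Saponify and perbenzylate 6 to the tri-O-benzyl diacid and convert it to the bis(acid chloride).
   - C-acylate the preformed enolate of methyl 2,2,4-trimethyl-3-oxopentanoate with it.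
   - Close each ring by Dieckmann attack of the unhindered arm CH2 on the methyl ester, then remove the benzyl groups by hydrogenolysis (H2, Pd/C).
3. **Step 2.** Reactivity and ee at peri-crowded 4-isopropylcoumarins are uncertain, and the sense of induction is unproven.
   - Fallback: switch to a C–i-Pr disconnection.
   - Make the 4,10-unsubstituted bis-coumarin from phloroglucinol and malic acid/H2SO4 (or a propiolate), and protect the OH.
   - Install both isopropyl groups by Cu/ferrocenyl-diphosphine-catalysed asymmetric conjugate addition of i-PrMgBr.
   - If catalysis fails altogether, open racemic 4 with (S)-1-phenylethylamine, separate the bis-amides, and relactonise with acid.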